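## Retrosynthetic overview

1. Target 22 ⇒ acetylation and Pd/CO lactonisation (C1–C18 and C18–O bonds) of enol triflate diol 20 ⇒ nine-membered ketone 16. The γ-lactone is the last ring closed.
2. 16 ⇒ key ring expansion. A C2 radical from epoxide 12 adds to the cyclopentanone C=O (C1–C2 bond, transient hydrindane), C1–C6 breaks and Br leaves C7. This takes the five-membered ring to nine members and sets C2 and the E C6=C7 alkene.
3. 12 ⇒ aldehyde 11 (+ CH2) ⇒ three-component conjugate addition/aldol of 5, 6 and 4 (C10–C11 and C3–C4 bonds). This sets C10, C3 and C4.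
4. 4 ⇒ bromo ketone 3 ⇒ bromine-induced 1,2-allyl shift of carbinol 2 (quaternary C6, C7–Br cis to CH3) ⇒ 2-methylcyclopentenone 1.
5. Ring order: cyclopentane (bought) → hydrindane (transient) → cyclononene → lactone.

Assumption: C-numbers are the xenicane numbers of the target (C1 lactone α-carbon, C2 ring-fusion CH, C3 CH bearing the side chain, C4 CHOAc, C5 CH2, C6 methyl-bearing alkene carbon, C7 alkene CH, C8 CH2, C9 alkene CH next to C1, C10 side-chain CH, C18 lactone C=O, C19 lactone OCH2), and of each chiral catalyst the antipode that gives the drawn enantiomer is used.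

## Route

Step 1
Reactants: 1 2-methylcyclopent-2-en-1-one
Product: 2 (1S)-2-methyl-1-(prop-2-enyl)cyclopent-2-en-1-ol
Conditions: Sn(CH2CH=CH2)4 (1.5 equiv), Ti(OiPr)4 (20 mol %), (S)-BINOL (20 mol %), iPrOH (20 equiv), CH2Cl2, rt
Reagents that add atoms: tetraallylstannane, C=CC[Sn](CC=C)(CC=C)CC=C
Why: Catalytic asymmetric carbonyl allylation (1,2-addition): the BINOL–titanium Lewis acid binds the enone carbonyl so that the allylstannane attacks one face only, which sets the carbinol centre, and the α-methyl group suppresses 1,4-addition.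

Step 2
Reactants: 2 (1S)-2-methyl-1-(prop-2-enyl)cyclopent-2-en-1-ol
Product: 3 (2S,3S)-3-bromo-2-methyl-2-(prop-2-enyl)cyclopentan-1-one (Br cis to CH3)
Conditions: NBS (1.05 equiv), CH2Cl2, −40 to 0 °C, dark
Reagents that add atoms: N-bromosuccinimide, O=C1CCC(=O)N1Br
Why: Halogen-induced semipinacol rearrangement (1,2-shift): Br+ is taken up on the hydroxyl face of the electron-rich trisubstituted ring alkene (the monosubstituted allyl alkene is far less nucleophilic) and the anti-periplanar allyl group moves from the carbinol carbon to C6 as the C1 ketone forms, so quaternary C6 and C7–Br arise with Br trans to allyl and cis to CH3.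

Step 3
Reactants: 3 (2S,3S)-3-bromo-2-methyl-2-(prop-2-enyl)cyclopentan-1-one
Product: 4 2-[(1S,2S)-2-bromo-1-methyl-5-oxocyclopentyl]acetaldehyde
Conditions: O3, CH2Cl2/MeOH, −78 °C; Me2S, −78 °C to rt
Reagents that add atoms: ozone, [O-][O+]=O
Why: Ozonolysis with reductive work-up cleaves the only alkene to the C4 aldehyde, and the ketone, the secondary bromide and both stereocentres are untouched.

Step 4
Reactants: 4 2-[(1S,2S)-2-bromo-1-methyl-5-oxocyclopentyl]acetaldehyde; 5 5-bromo-2-methylpent-2-ene; 6 S-ethyl (E)-but-2-enethioate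
Product: 9 S-ethyl (2R,3R)-4-[(1S,2S)-2-bromo-1-methyl-5-oxocyclopentyl]-3-hydroxy-2-[(2R)-6-methylhept-5-en-2-yl]butanethioate, via homoprenylmagnesium bromide 7 (not isolated), via magnesium thioester enolate 8 (not isolated)
Conditions: 5, Mg, Et2O, reflux; 6 (1.3 equiv), CuBr·SMe2 (5 mol %), (S)-1-[(R)-2-(diphenylphosphino)ferrocenyl]ethyldicyclohexylphosphine (6 mol %), t-BuOMe, −75 °C, 7 (1.2 equiv) over 1 h; 4 (1.0 equiv), −75 °C, 2 h; aq NH4Cl at −75 °C
Reagents that add atoms: none
Why: Enantioselective conjugate addition of a Grignard reagent under monovalent copper catalysis followed by aldol trapping: the chiral diphosphine–copper catalyst sets C10 (R), the (Z)-enolate 8 adds to the aldehyde rather than the hindered ketone through a closed chair (anti aldol, C3/C4) on the face opposite the homoprenyl chain (A1,3 strain), and the cold quench keeps the aldolate away from the ketone.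

Step 5
Reactants: 9 S-ethyl (2R,3R)-4-[(1S,2S)-2-bromo-1-methyl-5-oxocyclopentyl]-3-hydroxy-2-[(2R)-6-methylhept-5-en-2-yl]butanethioate
Product: 10 S-ethyl (2R,3R)-4-[(1S,2S)-2-bromo-1-methyl-5-oxocyclopentyl]-3-(tert-butyldimethylsilyloxy)-2-[(2R)-6-methylhept-5-en-2-yl]butanethioate
Conditions: TBSOTf, 2,6-lutidine, CH2Cl2, −78 to 0 °C
Reagents that add atoms: tert-butyldimethylsilyl triflate, CC(C)(C)[Si](C)(C)OS(=O)(=O)C(F)(F)F
Why: Silyl ether formation under non-basic conditions blocks O4, so no alkoxide can add to the C1 ketone or trigger retro-aldol cleavage later, and no stereocentre changes.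

Step 6
Reactants: 10 S-ethyl (2R,3R)-4-[(1S,2S)-2-bromo-1-methyl-5-oxocyclopentyl]-3-(tert-butyldimethylsilyloxy)-2-[(2R)-6-methylhept-5-en-2-yl]butanethioate
Product: 11 (2R,3R)-4-[(1S,2S)-2-bromo-1-methyl-5-oxocyclopentyl]-3-(tert-butyldimethylsilyloxy)-2-[(2R)-6-methylhept-5-en-2-yl]butanal
Conditions: Et3SiH, 10% Pd/C, acetone, rt
Reagents that add atoms: none
Why: Fukuyama reduction turns only the thioester into the aldehyde under neutral aprotic conditions that leave the ketone, the trisubstituted alkene, the hindered secondary bromide and the α-stereocentre C3 alone.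

Step 7
Reactants: 11 (2R,3R)-4-[(1S,2S)-2-bromo-1-methyl-5-oxocyclopentyl]-3-(tert-butyldimethylsilyloxy)-2-[(2R)-6-methylhept-5-en-2-yl]butanal
Product: 12 (2S,3S)-3-bromo-2-[(2R,3S,4R)-2-(tert-butyldimethylsilyloxy)-4,8-dimethyl-3-(oxiran-2-yl)non-7-enyl]-2-methylcyclopentan-1-one (both epimers at the oxirane CH, C2)
Conditions: Me3SI, n-BuLi, THF, −10 °C; 11, −10 to 0 °C
Reagents that add atoms: trimethylsulfonium iodide, C[S+](C)C.[I-]
Why: Corey–Chaykovsky epoxidation adds C19 to the aldehyde much faster than to the ketone flanked by the quaternary carbon and does not touch the alkene, and the epimer ratio at C2 does not matter because C2 becomes planar in step 8.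

Step 8
Reactants: 12 (2S,3S)-3-bromo-2-[(2R,3S,4R)-2-(tert-butyldimethylsilyloxy)-4,8-dimethyl-3-(oxiran-2-yl)non-7-enyl]-2-methylcyclopentan-1-one
Product: 16 (2R,3S,4R,6E)-4-(tert-butyldimethylsilyloxy)-2-(hydroxymethyl)-6-methyl-3-[(2R)-6-methylhept-5-en-2-yl]cyclonon-6-en-1-one, via carbon radical 13 (not isolated), via alkoxyl radical 14 (not isolated), via titanium alkoxide 15 (not isolated)
Conditions: Cp2TiCl2 (2.5 equiv, Cp = C5H5), Zn, THF, rt, decanted; added over 3 h to 12 (5 mM in THF), rt; aq NaH2PO4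
Reagents that add atoms: none
Why: Proposed new method: Cp2TiCl (trivalent titanium) opens the terminal epoxide homolytically to the secondary C2 radical 13 (both epimers converge), the tetravalent titanium alkoxide on O19 binds the C1 ketone and guides a 6-exo attack of C2 on C1 through a chair with CH2O and the C3 side chain equatorial (sets C2 trans to C3) to give the cis-fused alkoxyl radical 14, whose C1–C6 bond is anti-periplanar to C7–Br with C8 anti to C5, so β-scission and loss of Br to a second Cp2TiCl are irreversible, drain the reversible carbonyl addition and give the nine-membered ketone with the E C6=C7 alkene; the closest known reactions are the Cp2TiCl cyclisation of epoxy ketones to cycloalkanols, the Dowd–Beckwith radical ring expansion and the Grob fragmentation of γ-halo alkoxides, whose merger into a four-atom ring expansion ended by halogen loss has not been described.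

Step 9
Reactants: 16 (2R,3S,4R,6E)-4-(tert-butyldimethylsilyloxy)-2-(hydroxymethyl)-6-methyl-3-[(2R)-6-methylhept-5-en-2-yl]cyclonon-6-en-1-one
Product: 17 (2R,3S,4R,6E)-4-(tert-butyldimethylsilyloxy)-2-[(tert-butyldimethylsilyloxy)methyl]-6-methyl-3-[(2R)-6-methylhept-5-en-2-yl]cyclonon-6-en-1-one
Conditions: TBSCl, imidazole, DMF, 0 °C to rt
Reagents that add atoms: tert-butyldimethylsilyl chloride, CC(C)(C)[Si](C)(C)Cl
Why: Silylation of the primary alcohol under weakly basic conditions prevents retro-aldol loss of C19 in the next step and does not epimerise C2.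

Step 10
Reactants: 17 (2R,3S,4R,6E)-4-(tert-butyldimethylsilyloxy)-2-[(tert-butyldimethylsilyloxy)methyl]-6-methyl-3-[(2R)-6-methylhept-5-en-2-yl]cyclonon-6-en-1-one
Product: 19 C1 enol triflate of 17 (C1=C9 double bond cis within the ring with OTf trans to C8; C6=C7 E), via potassium enolate 18 (not isolated)
Conditions: KN(SiMe3)2 (1.1 equiv), THF, −78 °C; N-(5-chloropyridin-2-yl)bis(trifluoromethanesulfonimide), −78 °C
Reagents that add atoms: N-(5-chloropyridin-2-yl)bis(trifluoromethanesulfonimide), FC(F)(F)S(=O)(=O)N(c1ccc(Cl)cn1)S(=O)(=O)C(F)(F)F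
Why: Kinetic enolisation and O-triflation: the bulky base removes a proton from the unhindered C9 methylene and not the tertiary C2–H, and the ring, which already holds one E alkene, only accommodates the ring-cis enolate, which fixes the C1=C9 geometry and leaves C2 intact.

Step 11
Reactants: 19 C1 enol triflate of 17
Product: 20 enol triflate diol (C4–OH and C19–OH free)
Conditions: HF·pyridine, pyridine, THF, 0 °C to rt
Reagents that add atoms: none
Why: Fluoride-mediated desilylation removes both silyl ethers under buffered conditions that enol triflates and the skipped diene tolerate.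

Step 12
Reactants: 20 enol triflate diol
Product: 22 target CNP0288725.2 (4-acetoxydictyolactone), via 4-hydroxydictyolactone 21 (not isolated)
Conditions: Pd(PPh3)4 (10 mol %), CO (1 atm), Et3N, MeCN, 60 °C; vent, then Ac2O, DMAP, rt, same flask
Reagents that add atoms: carbon monoxide, [C-]#[O+]; acetic anhydride, CC(=O)OC(C)=O
Why: Carbonylative lactonisation: zerovalent palladium inserts into C1–OTf with retention of the alkene geometry, CO insertion and capture by the primary C19–OH close the five-membered lactone faster than the hindered C4–OH could close a six-membered one, and DMAP-catalysed acetylation of C4–OH then gives the target without touching any stereocentre.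

## Compound list

1 | 2-methylcyclopent-2-en-1-one | CC1=CCCC1=O | starting material
2 | (1S)-2-methyl-1-(prop-2-enyl)cyclopent-2-en-1-ol | O[C@]1(CC=C)CCC=C1C | intermediate
3 | (2S,3S)-3-bromo-2-methyl-2-(prop-2-enyl)cyclopentan-1-one | O=C1CC[C@H](Br)[C@@]1(C)CC=C | intermediate
4 | 2-[(1S,2S)-2-bromo-1-methyl-5-oxocyclopentyl]acetaldehyde | O=C1CC[C@H](Br)[C@@]1(C)CC=O | intermediate
5 | 5-bromo-2-methylpent-2-ene | CC(C)=CCCBr | starting material
6 | S-ethyl (E)-but-2-enethioate | CCSC(=O)/C=C/C | starting material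
7 | (4-methylpent-3-enyl)magnesium bromide | CC(C)=CCC[Mg]Br | intermediate
8 | bromomagnesium (Z)-enolate of S-ethyl (R)-3,7-dimethyloct-6-enethioate | CCS/C(O[Mg]Br)=C\[C@H](C)CCC=C(C)C | intermediate
9 | S-ethyl (2R,3R)-4-[(1S,2S)-2-bromo-1-methyl-5-oxocyclopentyl]-3-hydroxy-2-[(2R)-6-methylhept-5-en-2-yl]butanethioate | CCSC(=O)[C@H]([C@H](C)CCC=C(C)C)[C@H](O)C[C@]1(C)[C@@H](Br)CCC1=O | intermediate
10 | O4-TBS ether of 9 | CCSC(=O)[C@H]([C@H](C)CCC=C(C)C)[C@H](O[Si](C)(C)C(C)(C)C)C[C@]1(C)[C@@H](Br)CCC1=O | intermediate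
11 | (2R,3R)-4-[(1S,2S)-2-bromo-1-methyl-5-oxocyclopentyl]-3-(tert-butyldimethylsilyloxy)-2-[(2R)-6-methylhept-5-en-2-yl]butanal | O=C[C@H]([C@H](C)CCC=C(C)C)[C@H](O[Si](C)(C)C(C)(C)C)C[C@]1(C)[C@@H](Br)CCC1=O | intermediate
12 | terminal epoxide from 11 (oxirane C2–O–C19, both C2 epimers) | C1OC1[C@H]([C@H](C)CCC=C(C)C)[C@H](O[Si](C)(C)C(C)(C)C)C[C@]2(C)[C@@H](Br)CCC2=O | intermediate
13 | secondary C2 radical carrying O19–TiClCp2 | Cl[Ti](OC[CH][C@H]([C@H](C)CCC=C(C)C)[C@H](O[Si](C)(C)C(C)(C)C)C[C@]1(C)[C@@H](Br)CCC1=O)(C2C=CC=C2)C2C=CC=C2 | intermediate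
14 | cis-fused hydrindane C1 alkoxyl radical (O1, CH3 and Br on one face of the five-membered ring) | [O][C@]12CC[C@H](Br)[C@@]1(C)C[C@@H](O[Si](C)(C)C(C)(C)C)[C@@H]([C@H](C)CCC=C(C)C)[C@@H]2CO[Ti](Cl)(C3C=CC=C3)C3C=CC=C3 | intermediate
15 | O19–TiClCp2 alkoxide of 16 | O=C1CC/C=C(C)/C[C@@H](O[Si](C)(C)C(C)(C)C)[C@@H]([C@H](C)CCC=C(C)C)[C@@H]1CO[Ti](Cl)(C2C=CC=C2)C2C=CC=C2 | intermediate
16 | (2R,3S,4R,6E)-4-(tert-butyldimethylsilyloxy)-2-(hydroxymethyl)-6-methyl-3-[(2R)-6-methylhept-5-en-2-yl]cyclonon-6-en-1-one | O=C1CC/C=C(C)/C[C@@H](O[Si](C)(C)C(C)(C)C)[C@@H]([C@H](C)CCC=C(C)C)[C@@H]1CO | intermediate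
17 | O19-TBS ether of 16 | O=C1CC/C=C(C)/C[C@@H](O[Si](C)(C)C(C)(C)C)[C@@H]([C@H](C)CCC=C(C)C)[C@@H]1CO[Si](C)(C)C(C)(C)C | intermediate
18 | potassium C1=C9 enolate of 17 (ring-cis) | [K+].[O-]/C1=C/C/C=C(C)/C[C@@H](O[Si](C)(C)C(C)(C)C)[C@@H]([C@H](C)CCC=C(C)C)[C@@H]1CO[Si](C)(C)C(C)(C)C | intermediate
19 | C1 enol triflate of 17 | FC(F)(F)S(=O)(=O)O/C1=C/C/C=C(C)/C[C@@H](O[Si](C)(C)C(C)(C)C)[C@@H]([C@H](C)CCC=C(C)C)[C@@H]1CO[Si](C)(C)C(C)(C)C | intermediate
20 | enol triflate diol | FC(F)(F)S(=O)(=O)O/C1=C/C/C=C(C)/C[C@@H](O)[C@@H]([C@H](C)CCC=C(C)C)[C@@H]1CO | intermediate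
21 | 4-hydroxydictyolactone (C4 alcohol of the target) | O[C@@H]1C/C(C)=C/C/C=C2/C(=O)OC[C@H]2[C@@H]1[C@H](C)CCC=C(C)C | intermediate
22 | CNP0288725.2, 4-acetoxydictyolactone (2S,3S,4R,10R) | CC(=O)O[C@@H]1C/C(C)=C/C/C=C2/C(=O)OC[C@H]2[C@@H]1[C@H](C)CCC=C(C)C | target

## Step count and risks

Total step count: 12. Longest linear sequence: 12 (from 1).

### Steps most likely to fail

**Step 8 (the new step).**
- Radical 13 may be reduced to the alkene by excess Cp2TiCl.
- It may close 6-exo onto the prenyl alkene.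
- It may take an allylic hydrogen from C12 by a 1,5-shift before it reaches the ketone.
- The fallback uses only known two-electron chemistry, sets out from 11 and comes back at 17.
- Wittig homologation of 11 with Ph3P=CHOMe gives the methyl enol ether F1.
- PPTS in wet acetone hydrolyses it to the one-carbon longer aldehyde F2.
- Pyrrolidine/AcOH-catalysed 6-enolexo aldolisation of the C19 aldehyde onto the C1 ketone gives the cis-fused hydroxy aldehyde F3, in which C2 equilibrates to the equatorial position trans to C3.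
- NaBH4 in MeOH gives the bromo diol F4, and TBSCl/imidazole gives the primary silyl ether F5.
- KN(SiMe3)2 in THF at 0 °C then triggers a classical Grob fragmentation (C7–Br anti-periplanar to C1–C6) to 17.

**Step 4.**
- The anti/anti sense of the three-component reaction rests on enolate geometry and A1,3 strain between two similar groups (CH3 and CH2R).
- The aldolate could also attack the ketone.
- The fallback sets out from 4 (with 5 and 6) and comes back at 11.
- The copper-catalysed conjugate addition is run alone and quenched to give S-ethyl (R)-3,7-dimethyloct-6-enethioate F6.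
- Fukuyama reduction gives (R)-citronellal F7.
- A D-proline-catalysed cross-aldol reaction (slow addition of F7 to 4, DMF, 4 °C) sets C3 and C4 under catalyst control and gives the anti β-hydroxy aldehyde F8.
- TBSOTf/2,6-lutidine then gives 11.

**Step 10.**
- Deprotonation at C2 with loss of the β-silyloxy group, or a wrong enolate geometry in the strained ring, would ruin the endgame.
- The fallback sets out from 17 and comes back at 21.
- Condensation with 2,4,6-triisopropylbenzenesulfonyl hydrazide gives the sulfonylhydrazone F9.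
- n-BuLi (Shapiro reaction, −78 to 0 °C) forms the vinyllithium on the less substituted C9 side, and CO2 traps it as the unsaturated acid F10.
- HF·pyridine removes both silyl groups, and the γ-hydroxy acid closes to 21, which is acetylated as in step 12.

## Further compounds

F1 | step 8 | methyl enol ether from 11 (MeO–C19H=C2H, E/Z mixture) | COC=C[C@H]([C@H](C)CCC=C(C)C)[C@H](O[Si](C)(C)C(C)(C)C)C[C@]1(C)[C@@H](Br)CCC1=O
F2 | step 8 | homologated aldehyde (OHC19–C2H2–C3) | O=CC[C@H]([C@H](C)CCC=C(C)C)[C@H](O[Si](C)(C)C(C)(C)C)C[C@]1(C)[C@@H](Br)CCC1=O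
F3 | step 8 | cis-fused hydrindane hydroxy aldehyde | O[C@]12CC[C@H](Br)[C@@]1(C)C[C@@H](O[Si](C)(C)C(C)(C)C)[C@@H]([C@H](C)CCC=C(C)C)[C@@H]2C=O
F4 | step 8 | cis-fused hydrindane bromo diol | O[C@]12CC[C@H](Br)[C@@]1(C)C[C@@H](O[Si](C)(C)C(C)(C)C)[C@@H]([C@H](C)CCC=C(C)C)[C@@H]2CO
F5 | step 8 | O19-TBS ether of F4 | O[C@]12CC[C@H](Br)[C@@]1(C)C[C@@H](O[Si](C)(C)C(C)(C)C)[C@@H]([C@H](C)CCC=C(C)C)[C@@H]2CO[Si](C)(C)C(C)(C)C
F6 | step 4 | S-ethyl (R)-3,7-dimethyloct-6-enethioate | CCSC(=O)C[C@H](C)CCC=C(C)C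
F7 | step 4 | (R)-citronellal | O=CC[C@H](C)CCC=C(C)C
F8 | step 4 | (2R,3R)-4-[(1S,2S)-2-bromo-1-methyl-5-oxocyclopentyl]-3-hydroxy-2-[(2R)-6-methylhept-5-en-2-yl]butanal | O=C[C@H]([C@H](C)CCC=C(C)C)[C@H](O)C[C@]1(C)[C@@H](Br)CCC1=O
F9 | step 10 | 2,4,6-triisopropylbenzenesulfonylhydrazone of 17 | CC(C)c1cc(C(C)C)c(c(C(C)C)c1)S(=O)(=O)NN=C1CC/C=C(C)/C[C@@H](O[Si](C)(C)C(C)(C)C)[C@@H]([C@H](C)CCC=C(C)C)[C@@H]1CO[Si](C)(C)C(C)(C)C
F10 | step 10 | C1 carboxylic acid (C1=C9 ring-cis, CO2H trans to C8) | OC(=O)/C1=C/C/C=C(C)/C[C@@H](O[Si](C)(C)C(C)(C)C)[C@@H]([C@H](C)CCC=C(C)C)[C@@H]1CO[Si](C)(C)C(C)(C)C
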